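## Retrosynthetic overview
- The target is the (2R,3R)-trans-2-aryl-3-methyl-1,4-benzodioxane. Both aromatic rings are bought, so the dioxane is the only ring formed, and it is closed in the third of four steps.
- The (E)-propenyl C=C is made last by olefination of a ring A aldehyde. Until then the formyl group keeps ring A electron-poor.
- The dioxane C-7–O bond is made by anodic oxidation of the open-chain 8-O-4' ether to a p-quinone methide, which the neighbouring ring A phenol traps. C-8 controls C-7.
- The C-8–O bond is made by Mitsunobu inversion of an (S)-1-arylpropan-2-ol with 3,4-dihydroxy-5-methoxybenzaldehyde.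
- The aryl–CH2 bond is made by opening (S)-propylene oxide, the only source of chirality, with a metalated 4-bromo-2,6-dimethoxyphenol.

Assumption: 4-bromo-2,6-dimethoxyphenol, (S)-propylene oxide, 3,4-dihydroxy-5-methoxybenzaldehyde and 5-(ethylsulfonyl)-1-phenyl-1H-tetrazole are catalogue items. C-7 (benzylic) and C-8 (methyl-bearing) follow neolignan numbering.

## Route

Step 1
Reactants: 1 4-bromo-2,6-dimethoxyphenol; 2 (S)-propylene oxide
Product: 4 (S)-4-(2-hydroxypropyl)-2,6-dimethoxyphenol, via dilithio aryl phenoxide 3 (not isolated)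
Conditions: n-BuLi (1.0 equiv), THF, −78 °C; t-BuLi (2.0 equiv), −78 °C, 30 min; CuI (10 mol %), 2 (1.5 equiv), −78 → 0 °C; then 1 M HCl
Reagents that add atoms: none
Why: Deprotonation followed by Br/Li exchange gives 3, and its copper-catalysed SN2 epoxide opening takes place only at the unsubstituted CH2 of 2, so the bought C–O stereocentre is untouched and carried into 4 as (S).

Step 2
Reactants: 4 (S)-4-(2-hydroxypropyl)-2,6-dimethoxyphenol; 5 3,4-dihydroxy-5-methoxybenzaldehyde
Product: 6 3-hydroxy-4-{[(2R)-1-(4-hydroxy-3,5-dimethoxyphenyl)propan-2-yl]oxy}-5-methoxybenzaldehyde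
Conditions: PPh3 (1.5 equiv), DIAD (1.5 equiv), 5 (1.5 equiv), THF, 0 °C → rt
Reagents that add atoms: none
Why: In this Mitsunobu etherification the 4-OH of 5 (para to CHO, pKa about 7.5) is roughly two pKa units more acidic than its 3-OH and than the syringyl OH of 4, so it alone serves as the nucleophile and displaces the activated secondary alcohol by SN2 with inversion, (S) to (R), which sets C-8 from the bought centre.

Step 3
Reactants: 6 3-hydroxy-4-{[(2R)-1-(4-hydroxy-3,5-dimethoxyphenyl)propan-2-yl]oxy}-5-methoxybenzaldehyde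
Product: 8 (2R,3R)-3-(4-hydroxy-3,5-dimethoxyphenyl)-8-methoxy-2-methyl-2,3-dihydro-1,4-benzodioxine-6-carbaldehyde, via p-quinone methide 7 (not isolated)
Conditions: graphite anode, Pt cathode, undivided cell, constant current 5 mA cm−2, 2.1 F mol−1, n-Bu4NPF6 (0.1 M), 2,6-lutidine (2 equiv), HFIP/CH2Cl2 1:4 (10 mM in 6), 0 °C → rt
Reagents that add atoms: none
Why: Proposed new method: this is an anodic intramolecular dehydrogenative benzylic C(sp3)–H/O–H coupling in which the syringyl phenol of 6 (expected to oxidise about 0.4 V below the formyl-deactivated ring A phenol, with its ortho and para coupling sites blocked) loses two electrons and two protons with lutidine assistance to give 7, which non-nucleophilic HFIP leaves free for 6-exo oxa-1,6-addition of the neighbouring ring A OH; in the allylic-strain-minimised conformer of 7 the C-8 H eclipses the exocyclic C=C and the methyl group and tethered oxygen lie on opposite faces, so the H-7/H-8 anti (trans, diequatorial) product forms and C-8 sets C-7 as R, which is also the thermodynamic isomer because the addition is reversible; H2 evolution at the cathode balances the cell, and the closest known reactions are Ag2O or DDQ oxidation of 4-alkyl-2,6-dimethoxyphenols to quinone methides and anodic benzylic methoxylation of 4-alkylphenols, neither shown for a diastereoselective closure to a 1,4-benzodioxane.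

Step 4
Reactants: 8 (2R,3R)-3-(4-hydroxy-3,5-dimethoxyphenyl)-8-methoxy-2-methyl-2,3-dihydro-1,4-benzodioxine-6-carbaldehyde
Product: 9 4-[(2R,3R)-5-methoxy-3-methyl-7-[(E)-prop-1-en-1-yl]-2,3-dihydro-1,4-benzodioxin-2-yl]-2,6-dimethoxyphenol
Conditions: 5-(ethylsulfonyl)-1-phenyl-1H-tetrazole (2.5 equiv), KN(SiMe3)2 (2.4 equiv), DME, −55 °C, 30 min; add 8, −55 → 0 °C; then AcOH
Reagents that add atoms: 5-(ethylsulfonyl)-1-phenyl-1H-tetrazole, CCS(=O)(=O)c1nnnn1-c1ccccc1
Why: In this Julia–Kocienski olefination the sulfonyl carbanion adds to the aryl aldehyde, and Smiles rearrangement with loss of SO2 and tetrazolate gives the (E)-alkene (typically above 95:5 for aryl aldehydes with potassium base in DME), while one equivalent of base only holds the phenol as its phenoxide and neither stereocentre is touched at low temperature.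

## Compound list
1 | 4-bromo-2,6-dimethoxyphenol | COc1cc(Br)cc(OC)c1O | starting material
2 | (S)-propylene oxide | C[C@H]1CO1 | starting material
3 | lithium 4-lithio-2,6-dimethoxyphenolate | [Li]Oc1c(OC)cc([Li])cc1OC | intermediate
4 | (S)-4-(2-hydroxypropyl)-2,6-dimethoxyphenol | C[C@H](O)Cc1cc(OC)c(O)c(OC)c1 | intermediate
5 | 3,4-dihydroxy-5-methoxybenzaldehyde | COc1cc(C=O)cc(O)c1O | starting material
6 | 3-hydroxy-4-{[(2R)-1-(4-hydroxy-3,5-dimethoxyphenyl)propan-2-yl]oxy}-5-methoxybenzaldehyde | C[C@H](Cc1cc(OC)c(O)c(OC)c1)Oc1c(O)cc(C=O)cc1OC | intermediate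
7 | 4-[(2R)-2-(4-formyl-2-hydroxy-6-methoxyphenoxy)propylidene]-2,6-dimethoxycyclohexa-2,5-dien-1-one | COC1=CC(=C[C@@H](C)Oc2c(O)cc(C=O)cc2OC)C=C(OC)C1=O | intermediate
8 | (2R,3R)-3-(4-hydroxy-3,5-dimethoxyphenyl)-8-methoxy-2-methyl-2,3-dihydro-1,4-benzodioxine-6-carbaldehyde (trans) | O=Cc1cc(OC)c2c(c1)O[C@H](c1cc(OC)c(O)c(OC)c1)[C@@H](C)O2 | intermediate
9 | 4-[(2R,3R)-5-methoxy-3-methyl-7-[(E)-prop-1-en-1-yl]-2,3-dihydro-1,4-benzodioxin-2-yl]-2,6-dimethoxyphenol | C/C=C/c1cc(OC)c2c(c1)O[C@H](c1cc(OC)c(O)c(OC)c1)[C@@H](C)O2 | target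

## Step count and risks
Total step count: 4. Longest linear sequence: 4 (1 → 4 → 6 → 8 → 9).

The three steps most likely to fail are steps 3, 2 and 1, in decreasing order of risk. They are listed below in route order.

**Step 1.**
- Risk: the lithium phenoxide may be poorly soluble or exchange slowly, which would give low conversion in the epoxide opening.
- Fallback: it sets out from 1 and comes back at 4, replacing the unprotected dianion with a protected aryl Grignard reagent. Silylation of 1 with TBSCl and imidazole in DMF gives tert-butyl(4-bromo-2,6-dimethoxyphenoxy)dimethylsilane F1. Magnesium insertion in THF gives [4-(tert-butyldimethylsilyloxy)-3,5-dimethoxyphenyl]magnesium bromide F2. Opening of 2 catalysed by CuI at −30 °C gives (S)-1-[4-(tert-butyldimethylsilyloxy)-3,5-dimethoxyphenyl]propan-2-ol F3. Treatment with n-Bu4NF in THF then releases 4.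

**Step 2.**
- Risks: O-alkylation of one of the other two phenols, E2 loss to the propenylphenol, and participation of the electron-rich aryl group that erodes the inversion.
- Fallback: it sets out from 4 and comes back at 6, replacing the redox condensation with pre-activation and a base-gated Williamson displacement.
  - MsCl (2.2 equiv) and Et3N in CH2Cl2 convert 4 into (S)-1-[3,5-dimethoxy-4-(methylsulfonyloxy)phenyl]propan-2-yl methanesulfonate F4. Its electron-withdrawing aryl mesylate removes the competing phenol and suppresses aryl participation.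
  - The weakly basic mono-phenoxide of 5 (K2CO3, 1.2 equiv, DMF, 60 °C, with known 4-O selectivity) displaces the alkyl mesylate with inversion. This gives 4-[(2R)-2-(4-formyl-2-hydroxy-6-methoxyphenoxy)propyl]-2,6-dimethoxyphenyl methanesulfonate F5.
  - NaOH in aqueous MeOH at 50 °C cleaves the aryl mesylate to give 6.

**Step 3 (the new step).**
- Risks: further oxidation of 8, which is still a syringyl phenol; tautomerisation of 7 to the achiral enol ether; and cathodic back-reduction of 7.
- Fallback: it sets out from 6 and comes back at 8, using only known chemistry in two separate stages.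
  - Stoichiometric DDQ in CH2Cl2/MeOH performs the known benzylic methoxylation of a 4-alkylphenol. The product is 3-hydroxy-4-{[(1RS,2R)-1-(4-hydroxy-3,5-dimethoxyphenyl)-1-methoxypropan-2-yl]oxy}-5-methoxybenzaldehyde F6, possibly mixed with some 8.
  - Catalytic p-TsOH in CH2Cl2 ionises the benzylic ether. The ortho phenol then closes the ring under thermodynamic control to trans-8, which is the established acid-mediated closure of 7-oxygenated 8-O-4' neolignans.

## Further compounds
F1 | step 1 | tert-butyl(4-bromo-2,6-dimethoxyphenoxy)dimethylsilane | COc1cc(Br)cc(OC)c1O[Si](C)(C)C(C)(C)C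
F2 | step 1 | [4-(tert-butyldimethylsilyloxy)-3,5-dimethoxyphenyl]magnesium bromide | COc1cc([Mg]Br)cc(OC)c1O[Si](C)(C)C(C)(C)C
F3 | step 1 | (S)-1-[4-(tert-butyldimethylsilyloxy)-3,5-dimethoxyphenyl]propan-2-ol | C[C@H](O)Cc1cc(OC)c(O[Si](C)(C)C(C)(C)C)c(OC)c1
F4 | step 2 | (S)-1-[3,5-dimethoxy-4-(methylsulfonyloxy)phenyl]propan-2-yl methanesulfonate | C[C@@H](Cc1cc(OC)c(OS(C)(=O)=O)c(OC)c1)OS(C)(=O)=O
F5 | step 2 | 4-[(2R)-2-(4-formyl-2-hydroxy-6-methoxyphenoxy)propyl]-2,6-dimethoxyphenyl methanesulfonate | C[C@H](Cc1cc(OC)c(OS(C)(=O)=O)c(OC)c1)Oc1c(O)cc(C=O)cc1OC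
F6 | step 3 | 3-hydroxy-4-{[(1RS,2R)-1-(4-hydroxy-3,5-dimethoxyphenyl)-1-methoxypropan-2-yl]oxy}-5-methoxybenzaldehyde | COC(c1cc(OC)c(O)c(OC)c1)[C@@H](C)Oc1c(O)cc(C=O)cc1OC
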